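- The left-handed product was what I wanted, and the decision for the next flask was whether 0.600 equiv of coupling partner was enough or whether more should be charged.
- At 30.0 h the readings gave an excess of 83.4% in elm with 1.3 equiv of partner, 87.4% in ash with 0.84 equiv, and 90.8% in alder with 0.60 equiv, so among these runs the excess read higher as the equivalents fell, but alder also differed in left-handed substrate, 0.50 M against 0.25 M in ash, and each reading of right-handed product scatters by 1 percentage point, so I took this as a hint and asked what the smaller charge would cost in product.
- I treated the coupling partner as the limiting reagent and took one turn of it per product, after the protic impurity had taken its own share. For ash that subtraction gave 39.5% against 39.6% of products read at 30.0 h, and for alder it gave 28.7% against 30.3%, with each reading scattering by 1 point.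
- For the new flask the same subtraction gave 27.5%, and I named this the usable-partner ceiling: coupling partner charged less protic impurity charged, over both substrates charged. I judged that ceiling worth that hint of a higher excess, so I kept 0.600 equiv and left the other charges as they were.

common to all: protic impurity 0.0125 M; free catalyst 2.5 mol%

| charge | left-handed substrate | right-handed substrate | coupling partner | remark | time |
|---|---|---|---|---|---|
| ash | 0.25 M | 0.25 M | 0.84 equiv | run made earlier |  |
| elm | 0.25 M | 0.25 M | 1.3 equiv | run made earlier |  |
| alder | 0.50 M | 0.50 M | 0.60 equiv | run made earlier |  |
| flask | 0.25 M | 0.25 M | 0.600 equiv |  | 25 h |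

| run | time / h | left-handed product / % | right-handed product / % | left-handed substrate / % |
|---|---|---|---|---|
| ash | 8.00 | 19.6 | 0.9 | 32.0 |
| ash | 15.0 | 28.5 | 0.4 | 30.1 |
| ash | 25.0 | 32.8 | 2.0 | 26.1 |
| ash | 30.0 | 37.1 | 2.5 | 28.4 |
| elm | 2.50 | 11.6 | 1.2 | 37.8 |
| elm | 6.00 | 24.7 | 3.1 | 26.9 |
| elm | 12.0 | 40.4 | 4.2 | 21.3 |
| elm | 30.0 | 53.1 | 4.8 | 17.3 |
| alder | 2.50 | 11.8 | 1.9 | 39.3 |
| alder | 6.00 | 21.6 | 1.6 | 31.7 |
| alder | 12.0 | 24.4 | 1.8 | 30.9 |
| alder | 30.0 | 28.9 | 1.4 | 35.1 |

(scatter of a reading: 1 percentage point)

- free catalyst is single-handed; left-handed substrate and right-handed substrate are mirror images of each other, charged as a racemate, each of them at the stated concentration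
- the numbers in the tables scatter by 1 percentage point (one standard deviation)
- an excess is below zero if the other one leads

- excess of left-handed product over right-handed product in the product at 30 min
- excess of left-handed product over right-handed product in the product at 25 h
- part of the left-handed substrate and right-handed substrate charged together that has reacted at 25 h

- The forecast, with the grounds “Stall points fit partner limitation”, gave 85% at 30 min, 87% at 25 h and 25.5% reacted, which stands below my ceiling.
- The flask gave 87.8% at 30 min, 90.6% at 25 h and 26.6% reacted, all within the forecast's margins.

    coupling partner + catalyst intermediate A → free catalyst + left-handed product (k = 0.330 /M/min)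
    coupling partner + catalyst intermediate B → free catalyst + right-handed product (k = 0.110 /M/min)
    coupling partner + protic impurity → quenched reagent (k = 0.100 /M/min)
    left-handed substrate ⇌ right-handed substrate (k = 8.50 × 10⁻⁴ /min)
    free catalyst + left-handed substrate ⇌ catalyst intermediate A (K = 73.0 /M, k = 5.80 /M/min)
    2 free catalyst → spent catalyst (k = 0.230 /M/min)
    free catalyst + right-handed substrate ⇌ catalyst intermediate B (K = 6.90 /M, k = 13.0 /M/min)

- At 25 h the flask stood 0.90 points below its ceiling, with 6.7% of its coupling partner left. I made the same subtraction for a neighbouring flask, like this one but charged with 0.150 equiv of coupling partner, and its ceiling came to 5.00%. That neighbour reacted 6.50% at 25 h, above its ceiling; it still held 23% of its protic impurity, had made 0.00962 M of quenched reagent against the 0.0125 M I had subtracted, and carried 1.07% of the substrates as catalyst intermediate A.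

(The data stem from a simulated flask for substances that don't exist; the scatter is artificial.)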